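The C5, C10, C9, C8 stereotetrad of ring B, with an oxidised one-carbon group (C11) on C9, is the retron of a [4+2] union of a C9=C10 enal with a C5=C6–C7=C8 diene, the two being linked through C1–C4 of ring A. A single Lewis-acid-promoted intramolecular Diels–Alder reaction therefore forms C5–C10 and C8–C9, closes rings A and B together and sets C5, C9 and C10 from the lone C3 carbinol centre. Its precursor is an acyclic (2E,8E,10E)-trienal bearing a 6R silyloxy group, a 7,7-dimethyl unit and a silyl-protected hydroxymethyl diene terminus. The C12–C16 chain and the C17 aldehyde are added afterwards.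

Key step: step 14

Conventions: ring compounds are discussed in labdane numbering (decalin C1–C10, C11 on C9, C17 on C8, C20 on C10); TBS = tert-butyldimethylsilyl, TES = triethylsilyl. The target is (3R,5S,8S,9R,10S) in this numbering.

Assumption: the oxazaborolidinone made from N-tosyl-L-valine is taken to give the 3R aldol with this unbranched aldehyde, in line with the usual facial sense of this promoter; the D-valine reagent is its mirror image.

Design remark: C17 is carried through the cycloaddition as a TBS ether. A benzyl-type ether would bind Me2AlCl more strongly, could ionise at the pentadienylic position and would not survive the alkene hydrogenation of step 15. The silyl ether avoids all three and leaves together with the C3 silyl group. The ring alkene is hydrogenated before the side chain is built, so it never competes with the vinyl group or the enoate.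

Step 1
Reactants: 1 geranyl acetate
Product: 2 (2E)-5-(3,3-dimethyloxiran-2-yl)-3-methylpent-2-en-1-yl acetate (6,7-epoxygeranyl acetate, racemic at the oxirane CH)
Conditions: mCPBA (1.05 equiv), CH2Cl2, 0 °C
Reagents that add atoms: mCPBA, OOC(=O)c1cccc(Cl)c1
Why: Prilezhaev epoxidation is electrophilic, so the remote, electron-rich trisubstituted alkene should react well ahead of the alkene deactivated by the allylic acetoxy group, and the racemic oxirane centre is of no consequence because step 2 removes it.

Step 2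
Reactants: 2 6,7-epoxygeranyl acetate
Product: 4 (2E)-3-methyl-6-oxohex-2-en-1-yl acetate, via vicinal diol 3 (not isolated)
Conditions: H5IO6 (1.2 equiv), THF/H2O, 0 °C → rt
Reagents that add atoms: none
Why: acid-promoted hydrolysis of the epoxide (water entering at the tertiary carbon) is followed in the same flask by Malaprade glycol cleavage, which expels the isopropylidene carbon as acetone and leaves the C3 aldehyde with its original epoxide oxygen, the alkene and the acetate being inert to periodic acid.

Step 3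
Reactants: 4 (2E)-3-methyl-6-oxohex-2-en-1-yl acetate; 5 1-methoxy-2-methyl-1-(trimethylsilyloxy)prop-1-ene
Product: 6 methyl (3R,6E)-8-acetoxy-3-hydroxy-2,2,6-trimethyloct-6-enoate
Conditions: N-Ts-L-valine (1.1 equiv), BH3·THF (1.0 equiv), CH2Cl2, 0 °C → rt; then 4 and 5 (1.2 equiv), −78 °C; aq. buffer, then dilute HCl
Reagents that add atoms: none
Why: Kiyooka-type Mukaiyama aldol, in which the aldehyde is activated on the electron-poor boron of the valine-derived oxazaborolidinone, whose isopropyl and tosyl groups shield one carbonyl face, so the silyl ketene acetal should add to the other face to give the 3R carbinol (labdane C3) together with C4, its gem-dimethyl pair and the ester carbon C5.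

Step 4
Reactants: 6 methyl (3R,6E)-8-acetoxy-3-hydroxy-2,2,6-trimethyloct-6-enoate
Product: 7 methyl (3R,6E)-8-acetoxy-3-[(tert-butyldimethylsilyl)oxy]-2,2,6-trimethyloct-6-enoate
Conditions: TBSOTf (1.3 equiv), 2,6-lutidine (2 equiv), CH2Cl2, −78 → 0 °C
Reagents that add atoms: TBSOTf, CC(C)(C)[Si](C)(C)OS(=O)(=O)C(F)(F)F
Why: the silyl triflate silylates the hindered secondary alcohol, which blocks retro-aldol cleavage in the later basic steps and provides the bulky C3 substituent that steers the cycloaddition.

Step 5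
Reactants: 7 methyl (3R,6E)-8-acetoxy-3-(TBSO)-2,2,6-trimethyloct-6-enoate
Product: 8 methyl (3R,6E)-3-[(tert-butyldimethylsilyl)oxy]-8-hydroxy-2,2,6-trimethyloct-6-enoate
Conditions: K2CO3 (0.3 equiv), MeOH, 0 °C → rt
Reagents that add atoms: none
Why: base-catalysed transesterification with methanol removes the unhindered acetate, whereas the neopentyl methyl ester can only exchange methoxide for methoxide and has neither an α-hydrogen nor a free β-hydroxyl through which it could eliminate or fragment.

Step 6
Reactants: 8 methyl (3R,6E)-3-(TBSO)-8-hydroxy-2,2,6-trimethyloct-6-enoate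
Product: 9 methyl (3R,6E)-3-[(tert-butyldimethylsilyl)oxy]-2,2,6-trimethyl-8-[(triethylsilyl)oxy]oct-6-enoate
Conditions: TESCl (1.2 equiv), imidazole (2 equiv), CH2Cl2, 0 °C
Reagents that add atoms: TESCl, CC[Si](CC)(CC)Cl
Why: silylation of the unhindered primary allylic alcohol installs a temporary TES group on C11 that survives hydride reduction, oxidation and olefination yet can later be removed in the presence of TBS ethers.

Step 7
Reactants: 9 methyl (3R,6E)-3-(TBSO)-2,2,6-trimethyl-8-(TESO)oct-6-enoate
Product: 10 (3R,6E)-3-[(tert-butyldimethylsilyl)oxy]-2,2,6-trimethyl-8-[(triethylsilyl)oxy]oct-6-en-1-ol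
Conditions: i-Bu2AlH (2.5 equiv), CH2Cl2, −78 → 0 °C; aq. KNaC4H4O6 (potassium sodium tartrate)
Reagents that add atoms: none
Why: excess i-Bu2AlH reduces the hindered ester through the aldehyde to the primary alcohol, the silyl ethers and the isolated alkene being inert to the hydride.

Step 8
Reactants: 10 (3R,6E)-3-(TBSO)-2,2,6-trimethyl-8-(TESO)oct-6-en-1-ol
Product: 11 (3R,6E)-3-[(tert-butyldimethylsilyl)oxy]-2,2,6-trimethyl-8-[(triethylsilyl)oxy]oct-6-enal
Conditions: Dess–Martin periodinane (1.3 equiv), NaHCO3, CH2Cl2, 0 °C → rt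
Reagents that add atoms: none
Why: Dess–Martin oxidation under buffered conditions converts the neopentyl alcohol into the aldehyde, which has no α-hydrogen and cannot epimerise or eliminate, and spares the TES ether that activated-DMSO oxidants could attack.

Step 9
Reactants: 11 (3R,6E)-3-(TBSO)-2,2,6-trimethyl-8-(TESO)oct-6-enal; 12 triethyl 4-phosphonocrotonate
Product: 13 ethyl (2E,4E,7R,10E)-7-[(tert-butyldimethylsilyl)oxy]-6,6,10-trimethyl-12-[(triethylsilyl)oxy]dodeca-2,4,10-trienoate
Conditions: 12 (1.5 equiv), LiN(SiMe3)2 (1.4 equiv), THF, −78 °C; then 11, −78 → 0 °C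
Reagents that add atoms: none
Why: Horner–Wadsworth–Emmons olefination with the lithiated phosphonocrotonate (reaction at the carbon next to phosphorus) adds C6, C7, C8 and C17 to the non-enolisable aldehyde, the stabilised reagent giving the E-alkene at C5=C6 while the C7=C8 geometry is carried over from the reagent.

Step 10
Reactants: 13 ethyl (2E,4E,7R,10E)-7-(TBSO)-6,6,10-trimethyl-12-(TESO)dodeca-2,4,10-trienoate
Product: 14 (2E,4E,7R,10E)-7-[(tert-butyldimethylsilyl)oxy]-6,6,10-trimethyl-12-[(triethylsilyl)oxy]dodeca-2,4,10-trien-1-ol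
Conditions: i-Bu2AlH (2.5 equiv), CH2Cl2, −78 °C; aq. KNaC4H4O6 (potassium sodium tartrate)
Reagents that add atoms: none
Why: i-Bu2AlH reduces the conjugated ester in a 1,2-fashion to the dienol at low temperature, which turns the electron-poor dienoate into the electron-rich diene needed for the cycloaddition and leaves the silyl ethers alone.

Step 11
Reactants: 14 (2E,4E,7R,10E)-7-(TBSO)-6,6,10-trimethyl-12-(TESO)dodeca-2,4,10-trien-1-ol
Product: 15 (2E,4E,7R,10E)-1,7-bis[(tert-butyldimethylsilyl)oxy]-6,6,10-trimethyl-12-[(triethylsilyl)oxy]dodeca-2,4,10-triene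
Conditions: TBSCl (1.2 equiv), imidazole (2.5 equiv), CH2Cl2, 0 °C → rt
Reagents that add atoms: TBSCl, CC(C)(C)[Si](C)(C)Cl
Why: standard silylation of the primary dienylic alcohol gives a C17 protecting group that is a poor Lewis base, is stable to hydrogenation and is cleaved later together with the C3 ether.

Step 12
Reactants: 15 (2E,4E,7R,10E)-1,7-bis(TBSO)-6,6,10-trimethyl-12-(TESO)dodeca-2,4,10-triene
Product: 16 (2E,6R,8E,10E)-6,12-bis[(tert-butyldimethylsilyl)oxy]-3,7,7-trimethyldodeca-2,8,10-trien-1-ol
Conditions: pyridinium p-toluenesulfonate (0.1 equiv), MeOH/CH2Cl2, 0 °C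
Reagents that add atoms: none
Why: acid-catalysed methanolysis cleaves the primary TES ether far faster than the primary or the hindered secondary TBS ether, which frees the C11 hydroxyl alone.

Step 13
Reactants: 16 (2E,6R,8E,10E)-6,12-bis(TBSO)-3,7,7-trimethyldodeca-2,8,10-trien-1-ol
Product: 17 (2E,6R,8E,10E)-6,12-bis[(tert-butyldimethylsilyl)oxy]-3,7,7-trimethyldodeca-2,8,10-trienal
Conditions: MnO2 (activated, 15 equiv), CH2Cl2, rt
Reagents that add atoms: none
Why: MnO2 oxidises only the allylic alcohol under neutral heterogeneous conditions and should give the E-enal with the silyl ethers, the diene and the alkene geometry intact.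

Step 14
Reactants: 17 (2E,6R,8E,10E)-6,12-bis(TBSO)-3,7,7-trimethyldodeca-2,8,10-trienal
Product: 18 (1R,2R,4aS,6R,8aR)-6-[(tert-butyldimethylsilyl)oxy]-2-{[(tert-butyldimethylsilyl)oxy]methyl}-5,5,8a-trimethyl-1,2,4a,5,6,7,8,8a-octahydronaphthalene-1-carbaldehyde (labdane numbering 3R,5S,8R,9R,10R; trans-fused; C20 methyl, C11 formyl, C17 and the C3 oxygen on one face, H5 on the other; C6=C7 alkene)
Conditions: Me2AlCl (1.5 equiv), CH2Cl2, −78 → −20 °C; aq. NaHCO3
Reagents that add atoms: none
Why: Me2AlCl binds the formyl oxygen of the s-trans enal and lowers its LUMO, so the tethered (E,E)-diene adds across C9=C10 in a concerted, asynchronous and suprafacial [4+2] cycloaddition; the closest known reaction class is the Lewis-acid-promoted type 1 intramolecular Diels–Alder reaction of 1,7,9-decatrienes carrying a terminally activated E-dienophile, which delivers trans-fused octalins. Ring B (C5–C10) closes as the new cyclohexene through the C8–C9 and C5–C10 bonds, and ring A (C1–C5 plus C10) closes in the same event as the tether ring, completed by the C5–C10 bond and adopting a chair-like shape in the transition state. The cis relation of C20 and C11 at C10 and C9 is a direct transcript of the E-enal, the cis relation of C4 and C17 at C5 and C8 is a transcript of the E,E-diene, and the endo placement of the aluminium-bound formyl group links the two pairs, which puts H5 anti to C20 (trans ring fusion) and C17 syn to C11. Absolute control comes from C3 alone: of the two endo chair transition states the one with the bulky silyloxy group equatorial should be favoured, so the new centres form with C20 on the face of the C3 oxygen. The selectivities needed are therefore endo over exo, secured by Lewis-acid complexation of the enal, and one diene face over the other, secured by the equatorial preference at C3 next to the C4 gem-dimethyl group, which also biases the tether towards the folded reactive conformer (Thorpe–Ingold effect) and so helps the congested C5–C10 bond to form. The C17 oxygen is a silyl ether, a poor donor that leaves the Lewis acid on the aldehyde and resists pentadienylic ionisation; C8 is formed epimeric to the target on purpose and is corrected in step 19.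

Step 15
Reactants: 18 octalin aldehyde
Product: 19 (1R,2R,4aS,6R,8aR)-6-[(tert-butyldimethylsilyl)oxy]-2-{[(tert-butyldimethylsilyl)oxy]methyl}-5,5,8a-trimethyldecahydronaphthalene-1-carbaldehyde
Conditions: H2 (1 atm), 10% Pd/C, EtOAc, rt
Reagents that add atoms: none
Why: heterogeneous syn hydrogenation saturates the only alkene, the cis-disubstituted C6=C7 bond, creating no stereocentre, while the silyl ethers and the hindered aldehyde are untouched.

Step 16
Reactants: 19 decalin aldehyde
Product: 20 (1R,2R,4aS,6R,8aS)-1-ethenyl-6-[(tert-butyldimethylsilyl)oxy]-2-{[(tert-butyldimethylsilyl)oxy]methyl}-5,5,8a-trimethyldecahydronaphthalene (locants as in 19)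
Conditions: Ph3PCH3Br (3 equiv), KN(SiMe3)2 (2.8 equiv), THF, 0 °C; then 19, −78 °C → rt
Reagents that add atoms: methyltriphenylphosphonium bromide, C[P+](c1ccccc1)(c1ccccc1)c1ccccc1.[Br-]
Why: Wittig methylenation with the small, highly nucleophilic non-stabilised ylide converts the hindered C11 aldehyde into the C11=C12 vinyl group faster than the base can enolise it, so C9, whose formyl group is already equatorial, keeps its configuration.

Step 17
Reactants: 20 vinyl decalin; 21 methyl (2Z)-3-iodobut-2-enoate
Product: 23 methyl (2Z)-5-[(1R,2R,4aS,6R,8aS)-6-[(tert-butyldimethylsilyl)oxy]-2-{[(tert-butyldimethylsilyl)oxy]methyl}-5,5,8a-trimethyldecahydronaphthalen-1-yl]-3-methylpent-2-enoate, via B-alkyl-9-BBN 22 (not isolated)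
Conditions: 9-BBN (2 equiv), THF, rt; then 21 (1.5 equiv), Pd(dppf)Cl2 (10 mol %), AsPh3 (10 mol %), aq. K3PO4, DMF, rt
Reagents that add atoms: none
Why: anti-Markovnikov hydroboration of the only alkene by 9-BBN places boron on C12, and the B-alkyl Suzuki–Miyaura coupling (oxidative addition of the alkenyl iodide to zerovalent palladium, base-assisted transfer of the primary alkyl group, reductive elimination) forms C12–C13 with retention of the iodide geometry, so the ester ends cis to the new chain (2Z).

Step 18
Reactants: 23 bis-TBS Z-enoate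
Product: 24 methyl (2Z)-5-[(1R,2R,4aS,6R,8aS)-6-hydroxy-2-(hydroxymethyl)-5,5,8a-trimethyldecahydronaphthalen-1-yl]-3-methylpent-2-enoate
Conditions: 48% aq. HF, MeCN, rt
Reagents that add atoms: none
Why: fluoride-assisted Si–O cleavage under acidic conditions removes the primary and the hindered secondary TBS ether in one operation without touching the methyl ester or the conjugated alkene.

Step 19
Reactants: 24 diol
Product: 26 methyl (2Z)-5-[(1R,2S,4aS,6R,8aS)-2-formyl-6-hydroxy-5,5,8a-trimethyldecahydronaphthalen-1-yl]-3-methylpent-2-enoate, via C8-epimeric aldehyde 25 (not isolated)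
Conditions: TEMPO (0.2 equiv), PhI(OAc)2 (1.2 equiv), CH2Cl2, rt; then DBU (4 equiv), rt
Reagents that add atoms: none
Why: the oxoammonium salt generated from TEMPO and PhI(OAc)2 oxidises the primary C17 alcohol much faster than the hindered secondary C3 alcohol and stops at the aldehyde in the absence of water, and DBU then equilibrates C8 through the enolate, moving the formyl group from the axial position, where it clashes 1,3-diaxially with the C20 methyl group, to the equatorial position trans to the C9 chain, which sets the last stereocentre under thermodynamic control.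

Compound list
1 | geranyl acetate | CC(C)=CCC/C(C)=C/COC(C)=O | starting material
2 | (2E)-5-(3,3-dimethyloxiran-2-yl)-3-methylpent-2-en-1-yl acetate (racemic oxirane centre) | CC(=O)OC/C=C(\C)CCC1OC1(C)C | intermediate
3 | (2E)-6,7-dihydroxy-3,7-dimethyloct-2-en-1-yl acetate (racemic) | CC(=O)OC/C=C(\C)CCC(O)C(C)(C)O | intermediate (not isolated)
4 | (2E)-3-methyl-6-oxohex-2-en-1-yl acetate | CC(=O)OC/C=C(\C)CCC=O | intermediate
5 | 1-methoxy-2-methyl-1-(trimethylsilyloxy)prop-1-ene | COC(O[Si](C)(C)C)=C(C)C | starting material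
6 | methyl (3R,6E)-8-acetoxy-3-hydroxy-2,2,6-trimethyloct-6-enoate | COC(=O)C(C)(C)[C@H](O)CC/C(C)=C/COC(C)=O | intermediate
7 | methyl (3R,6E)-8-acetoxy-3-[(tert-butyldimethylsilyl)oxy]-2,2,6-trimethyloct-6-enoate | COC(=O)C(C)(C)[C@H](O[Si](C)(C)C(C)(C)C)CC/C(C)=C/COC(C)=O | intermediate
8 | methyl (3R,6E)-3-[(tert-butyldimethylsilyl)oxy]-8-hydroxy-2,2,6-trimethyloct-6-enoate | COC(=O)C(C)(C)[C@H](O[Si](C)(C)C(C)(C)C)CC/C(C)=C/CO | intermediate
9 | methyl (3R,6E)-3-[(tert-butyldimethylsilyl)oxy]-2,2,6-trimethyl-8-[(triethylsilyl)oxy]oct-6-enoate | COC(=O)C(C)(C)[C@H](O[Si](C)(C)C(C)(C)C)CC/C(C)=C/CO[Si](CC)(CC)CC | intermediate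
10 | (3R,6E)-3-[(tert-butyldimethylsilyl)oxy]-2,2,6-trimethyl-8-[(triethylsilyl)oxy]oct-6-en-1-ol | OCC(C)(C)[C@H](O[Si](C)(C)C(C)(C)C)CC/C(C)=C/CO[Si](CC)(CC)CC | intermediate
11 | (3R,6E)-3-[(tert-butyldimethylsilyl)oxy]-2,2,6-trimethyl-8-[(triethylsilyl)oxy]oct-6-enal | O=CC(C)(C)[C@H](O[Si](C)(C)C(C)(C)C)CC/C(C)=C/CO[Si](CC)(CC)CC | intermediate
12 | triethyl 4-phosphonocrotonate | CCOC(=O)/C=C/CP(=O)(OCC)OCC | starting material
13 | ethyl (2E,4E,7R,10E)-7-[(tert-butyldimethylsilyl)oxy]-6,6,10-trimethyl-12-[(triethylsilyl)oxy]dodeca-2,4,10-trienoate | CCOC(=O)/C=C/C=C/C(C)(C)[C@H](O[Si](C)(C)C(C)(C)C)CC/C(C)=C/CO[Si](CC)(CC)CC | intermediate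
14 | (2E,4E,7R,10E)-7-[(tert-butyldimethylsilyl)oxy]-6,6,10-trimethyl-12-[(triethylsilyl)oxy]dodeca-2,4,10-trien-1-ol | OC/C=C/C=C/C(C)(C)[C@H](O[Si](C)(C)C(C)(C)C)CC/C(C)=C/CO[Si](CC)(CC)CC | intermediate
15 | (2E,4E,7R,10E)-1,7-bis[(tert-butyldimethylsilyl)oxy]-6,6,10-trimethyl-12-[(triethylsilyl)oxy]dodeca-2,4,10-triene | CC(C)(C)[Si](C)(C)OC/C=C/C=C/C(C)(C)[C@H](O[Si](C)(C)C(C)(C)C)CC/C(C)=C/CO[Si](CC)(CC)CC | intermediate
16 | (2E,6R,8E,10E)-6,12-bis[(tert-butyldimethylsilyl)oxy]-3,7,7-trimethyldodeca-2,8,10-trien-1-ol | OC/C=C(\C)CC[C@@H](O[Si](C)(C)C(C)(C)C)C(C)(C)/C=C/C=C/CO[Si](C)(C)C(C)(C)C | intermediate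
17 | (2E,6R,8E,10E)-6,12-bis[(tert-butyldimethylsilyl)oxy]-3,7,7-trimethyldodeca-2,8,10-trienal (key-step precursor) | O=C/C=C(\C)CC[C@@H](O[Si](C)(C)C(C)(C)C)C(C)(C)/C=C/C=C/CO[Si](C)(C)C(C)(C)C | intermediate
18 | (1R,2R,4aS,6R,8aR)-6-[(tert-butyldimethylsilyl)oxy]-2-{[(tert-butyldimethylsilyl)oxy]methyl}-5,5,8a-trimethyl-1,2,4a,5,6,7,8,8a-octahydronaphthalene-1-carbaldehyde (key-step product) | O=C[C@@H]1[C@H](CO[Si](C)(C)C(C)(C)C)C=C[C@@H]2C(C)(C)[C@H](O[Si](C)(C)C(C)(C)C)CC[C@@]12C | intermediate
19 | (1R,2R,4aS,6R,8aR)-6-[(tert-butyldimethylsilyl)oxy]-2-{[(tert-butyldimethylsilyl)oxy]methyl}-5,5,8a-trimethyldecahydronaphthalene-1-carbaldehyde | O=C[C@@H]1[C@H](CO[Si](C)(C)C(C)(C)C)CC[C@@H]2C(C)(C)[C@H](O[Si](C)(C)C(C)(C)C)CC[C@@]12C | intermediate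
20 | (1R,2R,4aS,6R,8aS)-1-ethenyl-6-[(tert-butyldimethylsilyl)oxy]-2-{[(tert-butyldimethylsilyl)oxy]methyl}-5,5,8a-trimethyldecahydronaphthalene (locants as in 19) | C=C[C@@H]1[C@H](CO[Si](C)(C)C(C)(C)C)CC[C@@H]2C(C)(C)[C@H](O[Si](C)(C)C(C)(C)C)CC[C@@]12C | intermediate
21 | methyl (2Z)-3-iodobut-2-enoate | COC(=O)/C=C(/C)I | starting material
22 | 9-{2-[(1R,2R,4aS,6R,8aS)-6-[(tert-butyldimethylsilyl)oxy]-2-{[(tert-butyldimethylsilyl)oxy]methyl}-5,5,8a-trimethyldecahydronaphthalen-1-yl]ethyl}-9-borabicyclo[3.3.1]nonane | B1(CC[C@@H]3[C@H](CO[Si](C)(C)C(C)(C)C)CC[C@@H]4C(C)(C)[C@H](O[Si](C)(C)C(C)(C)C)CC[C@@]34C)C2CCCC1CCC2 | intermediate (not isolated)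
23 | methyl (2Z)-5-[(1R,2R,4aS,6R,8aS)-6-[(tert-butyldimethylsilyl)oxy]-2-{[(tert-butyldimethylsilyl)oxy]methyl}-5,5,8a-trimethyldecahydronaphthalen-1-yl]-3-methylpent-2-enoate | COC(=O)/C=C(/C)CC[C@@H]1[C@H](CO[Si](C)(C)C(C)(C)C)CC[C@@H]2C(C)(C)[C@H](O[Si](C)(C)C(C)(C)C)CC[C@@]12C | intermediate
24 | methyl (2Z)-5-[(1R,2R,4aS,6R,8aS)-6-hydroxy-2-(hydroxymethyl)-5,5,8a-trimethyldecahydronaphthalen-1-yl]-3-methylpent-2-enoate | COC(=O)/C=C(/C)CC[C@@H]1[C@H](CO)CC[C@@H]2C(C)(C)[C@H](O)CC[C@@]12C | intermediate
25 | methyl (2Z)-5-[(1R,2R,4aS,6R,8aS)-2-formyl-6-hydroxy-5,5,8a-trimethyldecahydronaphthalen-1-yl]-3-methylpent-2-enoate (C8 epimer of the target, axial formyl group) | COC(=O)/C=C(/C)CC[C@@H]1[C@H](C=O)CC[C@@H]2C(C)(C)[C@H](O)CC[C@@]12C | intermediate (not isolated)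
26 | methyl (2Z)-5-[(1R,2S,4aS,6R,8aS)-2-formyl-6-hydroxy-5,5,8a-trimethyldecahydronaphthalen-1-yl]-3-methylpent-2-enoate (CNP0188570.1) | COC(=O)/C=C(/C)CC[C@@H]1[C@@H](C=O)CC[C@@H]2C(C)(C)[C@H](O)CC[C@@]12C | target

Total step count: 19.
Longest linear sequence: 19 steps, from geranyl acetate 1 to target 26 (the route is fully linear; 5, 12 and 21 enter as purchased reagents).

Steps most likely to fail

Step 14 (key step). The cycloaddition may be too slow, because a β,β-disubstituted enal has to bond to a diene terminus that sits next to a quaternary carbon. Lewis-acid-driven E/Z isomerisation of the enal, ene-type or cationic cyclisation, or ionisation at the pentadienylic C17–O bond could then compete. Discrimination between the two diene faces by the single C3 centre may also be incomplete. The fallback activates the dienophile as an O-alkylated enal cation instead of a Lewis-acid complex. It sets out from trienal 17, which with Me3SiOCH2CH2OSiMe3 and catalytic Me3SiOTf in CH2Cl2 at −78 °C should give the trienyl 1,3-dioxolane F1. Catalytic TfOH (CH2Cl2, −78 → −40 °C) opens the acetal to an alkoxyallyl cation, which should undergo the ionic intramolecular Diels–Alder reaction well below the temperature the neutral enal needs and reclose to the octalin 1,3-dioxolane F2. Pyridinium p-toluenesulfonate in wet acetone then hydrolyses the acetal, and the route is rejoined at cycloadduct 18.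

Step 3. The enantioselectivity may erode, or the B–H bond of the promoter may reduce the aldehyde, when the stoichiometric oxazaborolidinone meets this functionalised aldehyde. The fallback sets the carbinol centre by reagent-controlled ketone reduction instead of by the aldol addition. It sets out from aldehyde 4 and ketene acetal 5, which with BF3·OEt2 in CH2Cl2 at −78 °C should give the racemic aldol F3. Dess–Martin oxidation gives the β-keto ester F4. Corey–Bakshi–Shibata reduction with the (S)-2-methyl-oxazaborolidine catalyst and catecholborane (toluene, −78 °C), in which the quaternary C(CH3)2CO2CH3 group acts as the large substituent, should return the 3R alcohol, and the route is rejoined at 6.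

Step 17. Transfer of the hindered primary alkyl group from boron to palladium may be slow and lose out to protodeboronation, and the iodoenoate may partly isomerise from Z to E under the basic palladium conditions. The fallback builds the trisubstituted Z-enoate by syn carbocupration instead of cross-coupling. It sets out from alkene 20, which on hydroboration with 9-BBN and oxidation with NaOH/H2O2 should give the C12 primary alcohol F5. I2, PPh3 and imidazole convert it into the primary iodide F6. LiC≡CH·H2NCH2CH2NH2 in DMSO gives the terminal alkyne F7, and n-BuLi followed by ClCO2CH3 (THF, −78 °C) gives the alkynoate F8. Me2CuLi in THF at −78 °C with a cold proton quench adds methyl and hydrogen syn across the triple bond, which places the ring-bearing chain cis to the ester, and the route is rejoined at Z-enoate 23.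

Further compounds
F1 | step 14 | 2-[(1E,5R,7E,9E)-5,11-bis[(tert-butyldimethylsilyl)oxy]-2,6,6-trimethylundeca-1,7,9-trien-1-yl]-1,3-dioxolane | O1CCOC1/C=C(\C)CC[C@@H](O[Si](C)(C)C(C)(C)C)C(C)(C)/C=C/C=C/CO[Si](C)(C)C(C)(C)C
F2 | step 14 | 2-[(1R,2R,4aS,6R,8aR)-6-[(tert-butyldimethylsilyl)oxy]-2-{[(tert-butyldimethylsilyl)oxy]methyl}-5,5,8a-trimethyl-1,2,4a,5,6,7,8,8a-octahydronaphthalen-1-yl]-1,3-dioxolane | O1CCOC1[C@@H]2[C@H](CO[Si](C)(C)C(C)(C)C)C=C[C@@H]3C(C)(C)[C@H](O[Si](C)(C)C(C)(C)C)CC[C@@]23C
F3 | step 3 | methyl (6E)-8-acetoxy-3-hydroxy-2,2,6-trimethyloct-6-enoate (racemic) | COC(=O)C(C)(C)C(O)CC/C(C)=C/COC(C)=O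
F4 | step 3 | methyl (6E)-8-acetoxy-2,2,6-trimethyl-3-oxooct-6-enoate | COC(=O)C(C)(C)C(=O)CC/C(C)=C/COC(C)=O
F5 | step 17 | 2-[(1R,2R,4aS,6R,8aS)-6-[(tert-butyldimethylsilyl)oxy]-2-{[(tert-butyldimethylsilyl)oxy]methyl}-5,5,8a-trimethyldecahydronaphthalen-1-yl]ethan-1-ol | OCC[C@@H]1[C@H](CO[Si](C)(C)C(C)(C)C)CC[C@@H]2C(C)(C)[C@H](O[Si](C)(C)C(C)(C)C)CC[C@@]12C
F6 | step 17 | (1R,2R,4aS,6R,8aS)-1-(2-iodoethyl)-6-[(tert-butyldimethylsilyl)oxy]-2-{[(tert-butyldimethylsilyl)oxy]methyl}-5,5,8a-trimethyldecahydronaphthalene (locants as in 19) | ICC[C@@H]1[C@H](CO[Si](C)(C)C(C)(C)C)CC[C@@H]2C(C)(C)[C@H](O[Si](C)(C)C(C)(C)C)CC[C@@]12C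
F7 | step 17 | (1R,2R,4aS,6R,8aS)-1-(but-3-yn-1-yl)-6-[(tert-butyldimethylsilyl)oxy]-2-{[(tert-butyldimethylsilyl)oxy]methyl}-5,5,8a-trimethyldecahydronaphthalene (locants as in 19) | C#CCC[C@@H]1[C@H](CO[Si](C)(C)C(C)(C)C)CC[C@@H]2C(C)(C)[C@H](O[Si](C)(C)C(C)(C)C)CC[C@@]12C
F8 | step 17 | methyl 5-[(1R,2R,4aS,6R,8aS)-6-[(tert-butyldimethylsilyl)oxy]-2-{[(tert-butyldimethylsilyl)oxy]methyl}-5,5,8a-trimethyldecahydronaphthalen-1-yl]pent-2-ynoate | COC(=O)C#CCC[C@@H]1[C@H](CO[Si](C)(C)C(C)(C)C)CC[C@@H]2C(C)(C)[C@H](O[Si](C)(C)C(C)(C)C)CC[C@@]12C
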